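**Retrosynthetic overview**

- Rings: A = benzo ring of the dihydrobenzofuran; B = its dihydrofuran ring (O-1, C-2, C-3, C-3a, C-7a); C = guaiacyl ring on C-2; D = γ-butyrolactone; E = central guaiacyl ring carrying the diol arm; F = guaiacyl ring of the diol arm. The last operations are fluoride desilylation and, before it, trans-selective alkylation of the ring D enolate of the ring E/F fragment with the ring A/B/C benzyl bromide.
- Ring B is closed by forming C-2–C-3: enantioselective intramolecular 1,5 C–H insertion of an aryl(ester) divalent-rhodium carbene into the O–CH2–aryl group of a vanillyl ether, followed in the same flask by epimerisation to the trans ester. The achiral precursor comes from 5-iodovanillin by Mitsunobu etherification and Pd coupling with ethyl diazoacetate.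
- Enabling feature: the ether methylene that becomes C-2 lies five atoms from the carbene carbon (future C-3, on ring A ortho to O-1), and its C–H bonds are activated by O-1 and by the electron-rich ring C.
- The anti-1,3-diol arm on ring E comes from a magnesium-catalysed anti-aldol of a ring E arylacetyl oxazolidinone (made by Pd α-arylation of a zinc imide enolate) with silylated vanillin. Ring D comes from oxazolidinone-controlled alkylation of a succinate imide with the ring E benzyl bromide, then reduction and lactonisation.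
- Order of ring formation: ring B (step 7), then ring D (step 22); rings A, C, E and F are purchased arenes.

Key step: step 7

**Abbreviations.** TIPSO = triisopropylsilyloxy; TBSO = tert-butyldimethylsilyloxy; TESO = triethylsilyloxy; Rh2(S-PTTL)4 = dirhodium tetrakis[N-phthaloyl-(S)-tert-leucinate]; Q-Phos = 1,2,3,4,5-pentaphenyl-1'-(di-tert-butylphosphino)ferrocene; ArE = 3-{(1S,2S)-1,3-bis(TBSO)-1-[3-methoxy-4-(TIPSO)phenyl]propan-2-yl}-5-methoxy-4-(TIPSO)phenyl.

**Remark on the chemistry.** Rh2(S-PTTL)4 is assumed to select the benzylic hydrogen that leads to the (2R) centre; both antipodes of the catalyst are available, so an opposite sense on this substrate would be met by using Rh2(R-PTTL)4 with no other change.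

**Route**

Step 1
Reactants: 1 vanillin (4-hydroxy-3-methoxybenzaldehyde)
Product: 2 3-methoxy-4-(TIPSO)benzaldehyde
Conditions: TIPSCl, imidazole, DMF, rt
Reagents that add atoms: triisopropylsilyl chloride, CC(C)[Si](Cl)(C(C)C)C(C)C
Why: Silyl ether formation on the phenol; the bulky TIPS group is chosen to survive bases, hydrides and mild acid until the final fluoride step.

Step 2
Reactants: 2 3-methoxy-4-(TIPSO)benzaldehyde
Product: 3 [3-methoxy-4-(TIPSO)phenyl]methanol
Conditions: NaBH4, MeOH–THF, 0 °C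
Reagents that add atoms: none
Why: Borohydride reduction of an aromatic aldehyde to the benzylic alcohol, to which the aryl silyl ether is inert.

Step 3
Reactants: 3 [3-methoxy-4-(TIPSO)phenyl]methanol; 4 5-iodovanillin (4-hydroxy-3-iodo-5-methoxybenzaldehyde)
Product: 5 3-iodo-5-methoxy-4-{[3-methoxy-4-(TIPSO)benzyl]oxy}benzaldehyde
Conditions: PPh3, DIAD, THF, 0 °C → rt
Reagents that add atoms: none
Why: Mitsunobu etherification, in which the acidic phenol of 4 (para-formyl, ortho-iodo) is alkylated by the activated primary benzylic alcohol under neutral conditions that spare the aryl silyl ether.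

Step 4
Reactants: 5 3-iodo-5-methoxy-4-{[3-methoxy-4-(TIPSO)benzyl]oxy}benzaldehyde
Product: 6 (3-iodo-5-methoxy-4-{[3-methoxy-4-(TIPSO)benzyl]oxy}phenyl)methanol
Conditions: NaBH4, MeOH–THF, 0 °C
Reagents that add atoms: none
Why: Borohydride reduction of the aldehyde, which would otherwise intercept the carbene later; aryl iodide and ethers are untouched.

Step 5
Reactants: 6 (3-iodo-5-methoxy-4-{[3-methoxy-4-(TIPSO)benzyl]oxy}phenyl)methanol
Product: 7 triethyl[(3-iodo-5-methoxy-4-{[3-methoxy-4-(TIPSO)benzyl]oxy}benzyl)oxy]silane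
Conditions: TESCl, imidazole, CH2Cl2, 0 °C
Reagents that add atoms: triethylsilyl chloride, CC[Si](Cl)(CC)CC
Why: Silylation masks the O–H bond (a site for carbene O–H insertion) as a primary TES ether that can later be removed in the presence of TBS and aryl TIPS ethers.

Step 6
Reactants: 7 triethyl[(3-iodo-5-methoxy-4-{[3-methoxy-4-(TIPSO)benzyl]oxy}benzyl)oxy]silane; 8 ethyl diazoacetate
Product: 9 ethyl 2-diazo-2-(3-methoxy-2-{[3-methoxy-4-(TIPSO)benzyl]oxy}-5-[(TESO)methyl]phenyl)acetate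
Conditions: Pd(PPh3)4 (5 mol%), Ag2CO3 (0.5 equiv), Et3N, toluene, rt
Reagents that add atoms: none
Why: Palladium-catalysed cross-coupling of an aryl iodide with the C–H bond of an acceptor diazoacetate with retention of the diazo group (oxidative addition to zerovalent palladium, silver-assisted palladation of the diazo carbon, reductive elimination) gives the donor/acceptor diazo ester directly at room temperature.

Step 7
Reactants: 9 ethyl 2-diazo-2-(3-methoxy-2-{[3-methoxy-4-(TIPSO)benzyl]oxy}-5-[(TESO)methyl]phenyl)acetate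
Product: 11 ethyl (2R,3R)-7-methoxy-2-[3-methoxy-4-(TIPSO)phenyl]-5-[(TESO)methyl]-2,3-dihydrobenzofuran-3-carboxylate (trans), via cis ester 10 (not isolated)
Conditions: Rh2(S-PTTL)4 (1 mol%), toluene, −60 °C, slow addition of 9; then DBU, −60 → 40 °C
Reagents that add atoms: none
Why: Loss of N2 from 9 on the chiral dirhodium tetracarboxylate gives an electrophilic aryl(ester) divalent-rhodium carbene at the future C-3, which inserts into one of the two enantiotopic C–H bonds of the O–CH2–aryl group through a concerted but asynchronous three-centre transition state with hydride-transfer character, so that the C-2–C-3 bond forms and ring B closes. The closest known reaction type is the enantioselective intramolecular 1,5 C–H insertion of alkyl 2-(2-benzyloxyaryl)-2-diazoacetates under chiral dirhodium carboxylate catalysis, which gives cis-2-aryl-2,3-dihydrobenzofuran-3-carboxylates. Ring B (O-1, C-2, C-3, C-3a, C-7a) is closed in the 1,5 mode, carbene carbon and C–H carbon meeting through a five-membered cyclic transition state. C-2 is set by the catalyst, whose chiral carboxylate pocket selects one benzylic hydrogen, while C-3 is formed cis under kinetic control (10) and is then epimerised alpha to the ester by DBU in the same flask to the thermodynamically preferred trans ester 11, so that its final configuration is relayed from C-2. The step needs site selectivity (the ether methylene against ring C, the methoxy groups and bimolecular pathways) and enantioselectivity; the first is secured because this methylene is the only C–H site five atoms from the carbene carbon and is activated by both O-1 and the electron-rich ring C, with the alcohol masked as its TES ether and slow addition at low temperature keeping the carbene concentration low, and the second rests on the catalyst.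

Step 8
Reactants: 11 ethyl (2R,3R)-7-methoxy-2-[3-methoxy-4-(TIPSO)phenyl]-5-[(TESO)methyl]-2,3-dihydrobenzofuran-3-carboxylate
Product: 12 {(2R,3S)-7-methoxy-2-[3-methoxy-4-(TIPSO)phenyl]-5-[(TESO)methyl]-2,3-dihydrobenzofuran-3-yl}methanol
Conditions: iBu2AlH (3 equiv), CH2Cl2, −78 → 0 °C; Rochelle salt work-up
Reagents that add atoms: none
Why: Hydride reduction of the ester to the primary alcohol; no stereocentre is touched (the C-3 descriptor changes only because of priorities) and the silyl ethers survive.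

Step 9
Reactants: 12 {(2R,3S)-7-methoxy-2-[3-methoxy-4-(TIPSO)phenyl]-5-[(TESO)methyl]-2,3-dihydrobenzofuran-3-yl}methanol
Product: 13 (2R,3S)-3-[(TBSO)methyl]-7-methoxy-2-[3-methoxy-4-(TIPSO)phenyl]-5-[(TESO)methyl]-2,3-dihydrobenzofuran
Conditions: TBSCl, imidazole, DMF, rt
Reagents that add atoms: tert-butyldimethylsilyl chloride, CC(C)(C)[Si](C)(C)Cl
Why: Silylation of the primary alcohol with a group that is clearly more robust than the TES ether, so that the two primary positions stay distinguishable.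

Step 10
Reactants: 13 (2R,3S)-3-[(TBSO)methyl]-7-methoxy-2-[3-methoxy-4-(TIPSO)phenyl]-5-[(TESO)methyl]-2,3-dihydrobenzofuran
Product: 14 {(2R,3S)-3-[(TBSO)methyl]-7-methoxy-2-[3-methoxy-4-(TIPSO)phenyl]-2,3-dihydrobenzofuran-5-yl}methanol
Conditions: PPTS (0.2 equiv), MeOH–CH2Cl2, 0 °C
Reagents that add atoms: none
Why: Selective acid-catalysed methanolysis of the primary TES ether, which is far more labile than the TBS and aryl TIPS ethers.

Step 11
Reactants: 14 {(2R,3S)-3-[(TBSO)methyl]-7-methoxy-2-[3-methoxy-4-(TIPSO)phenyl]-2,3-dihydrobenzofuran-5-yl}methanol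
Product: 15 (2R,3S)-5-(bromomethyl)-3-[(TBSO)methyl]-7-methoxy-2-[3-methoxy-4-(TIPSO)phenyl]-2,3-dihydrobenzofuran
Conditions: CBr4, PPh3, CH2Cl2, 0 °C; used directly
Reagents that add atoms: tetrabromomethane, BrC(Br)(Br)Br
Why: Appel reaction converts the benzylic alcohol into the bromide under neutral conditions compatible with the silyl ethers and the benzylic ring ether.

Step 12
Reactants: 16 methyl 3-bromo-4-hydroxy-5-methoxybenzoate
Product: 17 methyl 3-bromo-5-methoxy-4-(TIPSO)benzoate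
Conditions: TIPSOTf, 2,6-lutidine, CH2Cl2, 0 °C → rt
Reagents that add atoms: triisopropylsilyl trifluoromethanesulfonate, CC(C)[Si](OS(=O)(=O)C(F)(F)F)(C(C)C)C(C)C
Why: Silylation of a hindered, electron-poor phenol with the reactive silyl triflate gives a doubly ortho-flanked aryl silyl ether that should last to the final step.

Step 13
Reactants: 18 (4S)-4-benzyl-1,3-oxazolidin-2-one; 19 bromoacetyl bromide
Product: 20 (4S)-4-benzyl-3-(bromoacetyl)-1,3-oxazolidin-2-one
Conditions: n-BuLi, THF, −78 °C; then 19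
Reagents that add atoms: none
Why: N-acylation of the lithiated oxazolidinone by the acyl bromide, which is far more reactive than the alkyl bromide.

Step 14
Reactants: 20 (4S)-4-benzyl-3-(bromoacetyl)-1,3-oxazolidin-2-one; 17 methyl 3-bromo-5-methoxy-4-(TIPSO)benzoate
Product: 22 (4S)-4-benzyl-3-{2-[3-methoxy-5-(methoxycarbonyl)-2-(TIPSO)phenyl]acetyl}-1,3-oxazolidin-2-one, via bromozinc enolate 21 (not isolated)
Conditions: Zn dust, THF, rt; then 17, Pd(dba)2 (5 mol%), Q-Phos (5 mol%), THF, rt → 60 °C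
Reagents that add atoms: none
Why: Zinc inserts into the C–Br bond to give the Reformatsky reagent, which undergoes palladium-catalysed Negishi-type α-arylation with the aryl bromide (oxidative addition, transmetalation of the zinc enolate, reductive elimination); the nearly neutral zinc enolate tolerates the methyl ester and the imide.

Step 15
Reactants: 22 (4S)-4-benzyl-3-{2-[3-methoxy-5-(methoxycarbonyl)-2-(TIPSO)phenyl]acetyl}-1,3-oxazolidin-2-one; 2 3-methoxy-4-(TIPSO)benzaldehyde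
Product: 24 (4S)-4-benzyl-3-{(2R,3S)-3-hydroxy-2-[3-methoxy-5-(methoxycarbonyl)-2-(TIPSO)phenyl]-3-[3-methoxy-4-(TIPSO)phenyl]propanoyl}-1,3-oxazolidin-2-one, via trimethylsilyl ether 23 (not isolated)
Conditions: MgCl2 (20 mol%), Et3N, TMSCl, EtOAc, rt; then citric acid, MeOH, 0 °C
Reagents that add atoms: none
Why: Magnesium halide-catalysed anti-selective aldol addition of an N-acyloxazolidinone (soft enolisation, turnover by O-silylation), in which the magnesium-chelated Z-enolate is attacked on the face opposite the auxiliary benzyl group to set C-2 (R) and the boat-like transition state with the aromatic aldehyde sets the anti carbinol C-3 (S).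

Step 16
Reactants: 24 (4S)-4-benzyl-3-{(2R,3S)-3-hydroxy-2-[3-methoxy-5-(methoxycarbonyl)-2-(TIPSO)phenyl]-3-[3-methoxy-4-(TIPSO)phenyl]propanoyl}-1,3-oxazolidin-2-one
Product: 25 methyl 3-{(1S,2S)-1,3-dihydroxy-1-[3-methoxy-4-(TIPSO)phenyl]propan-2-yl}-5-methoxy-4-(TIPSO)benzoate
Conditions: LiBH4 (2 equiv), MeOH (2 equiv), THF, 0 °C
Reagents that add atoms: none
Why: Reductive cleavage of the N-acyloxazolidinone by LiBH4, the imide being far more electrophilic than the electron-rich, hindered methyl benzoate; the low temperature limits retro-aldol cleavage and neither stereocentre is touched.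

Step 17
Reactants: 25 methyl 3-{(1S,2S)-1,3-dihydroxy-1-[3-methoxy-4-(TIPSO)phenyl]propan-2-yl}-5-methoxy-4-(TIPSO)benzoate
Product: 26 methyl 3-{(1S,2S)-1,3-bis(TBSO)-1-[3-methoxy-4-(TIPSO)phenyl]propan-2-yl}-5-methoxy-4-(TIPSO)benzoate
Conditions: TBSOTf (2.5 equiv), 2,6-lutidine, CH2Cl2, −40 → 0 °C
Reagents that add atoms: tert-butyldimethylsilyl trifluoromethanesulfonate, CC(C)(C)[Si](C)(C)OS(=O)(=O)C(F)(F)F
Why: Bis-silylation with the silyl triflate protects the primary and the hindered benzylic secondary alcohol and blocks ionisation or retro-aldol-type loss of the carbinol in later basic steps.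

Step 18
Reactants: 26 methyl 3-{(1S,2S)-1,3-bis(TBSO)-1-[3-methoxy-4-(TIPSO)phenyl]propan-2-yl}-5-methoxy-4-(TIPSO)benzoate
Product: 27 ArE-methanol, (3-{(1S,2S)-1,3-bis(TBSO)-1-[3-methoxy-4-(TIPSO)phenyl]propan-2-yl}-5-methoxy-4-(TIPSO)phenyl)methanol
Conditions: iBu2AlH (2.5 equiv), CH2Cl2, −78 → 0 °C; Rochelle salt work-up
Reagents that add atoms: none
Why: Hydride reduction of the benzoate ester to the benzylic alcohol with all silyl ethers intact.

Step 19
Reactants: 27 ArE-methanol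
Product: 28 ArE-methyl bromide, 1-(bromomethyl)-3-{(1S,2S)-1,3-bis(TBSO)-1-[3-methoxy-4-(TIPSO)phenyl]propan-2-yl}-5-methoxy-4-(TIPSO)benzene
Conditions: CBr4, PPh3, CH2Cl2, 0 °C; used directly
Reagents that add atoms: tetrabromomethane, BrC(Br)(Br)Br
Why: Appel reaction under neutral conditions gives the benzylic bromide without ionising the silylated benzylic carbinol.

Step 20
Reactants: 18 (4S)-4-benzyl-1,3-oxazolidin-2-one; 29 methyl 4-chloro-4-oxobutanoate
Product: 30 (4S)-4-benzyl-3-(4-methoxy-4-oxobutanoyl)-1,3-oxazolidin-2-one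
Conditions: n-BuLi, THF, −78 °C; then 29
Reagents that add atoms: none
Why: N-acylation of the lithiated oxazolidinone by the acid chloride gives the succinate half-ester imide.

Step 21
Reactants: 30 (4S)-4-benzyl-3-(4-methoxy-4-oxobutanoyl)-1,3-oxazolidin-2-one; 28 ArE-methyl bromide
Product: 31 methyl (3S)-3-(ArE-methyl)-4-[(4S)-4-benzyl-2-oxo-1,3-oxazolidin-3-yl]-4-oxobutanoate
Conditions: NaN(SiMe3)2, THF, −78 °C; then 28, −78 → −20 °C
Reagents that add atoms: none
Why: Evans oxazolidinone alkylation, in which the chelated sodium Z-enolate (the imide α-position is deprotonated in preference to the ester α-position) is benzylated on the face opposite the auxiliary benzyl group, setting the future lactone C-4 as (S).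

Step 22
Reactants: 31 methyl (3S)-3-(ArE-methyl)-4-[(4S)-4-benzyl-2-oxo-1,3-oxazolidin-3-yl]-4-oxobutanoate
Product: 33 (4S)-4-(ArE-methyl)dihydrofuran-2(3H)-one, via hydroxy ester 32 (not isolated)
Conditions: NaBH4, THF–H2O (3:1), 0 °C → rt; then PPTS (cat.), toluene, 50 °C
Reagents that add atoms: none
Why: Borohydride reduction of the imide in aqueous THF releases the auxiliary and leaves the methyl ester, and the resulting γ-hydroxy ester closes ring D by 5-exo-trig acyl substitution (lactonisation) without involving the stereocentre.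

Step 23
Reactants: 33 (4S)-4-(ArE-methyl)dihydrofuran-2(3H)-one; 15 (2R,3S)-5-(bromomethyl)-3-[(TBSO)methyl]-7-methoxy-2-[3-methoxy-4-(TIPSO)phenyl]-2,3-dihydrobenzofuran
Product: 34 (3S,4S)-4-(ArE-methyl)-3-({(2R,3S)-3-[(TBSO)methyl]-7-methoxy-2-[3-methoxy-4-(TIPSO)phenyl]-2,3-dihydrobenzofuran-5-yl}methyl)dihydrofuran-2(3H)-one
Conditions: LiN(SiMe3)2, THF, −78 °C; then 15, DMPU, −78 → −30 °C
Reagents that add atoms: none
Why: SN2 alkylation of the lithium enolate of a β-substituted γ-butyrolactone with a benzylic bromide, the electrophile entering anti to the C-4 arylmethyl group so that C-3 is set as (S) in the trans lactone.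

Step 24
Reactants: 34 (3S,4S)-4-(ArE-methyl)-3-({(2R,3S)-3-[(TBSO)methyl]-7-methoxy-2-[3-methoxy-4-(TIPSO)phenyl]-2,3-dihydrobenzofuran-5-yl}methyl)dihydrofuran-2(3H)-one
Product: 35 (3S,4S)-4-{3-[(1S,2S)-1,3-dihydroxy-1-(4-hydroxy-3-methoxyphenyl)propan-2-yl]-4-hydroxy-5-methoxybenzyl}-3-{[(2R,3S)-2-(4-hydroxy-3-methoxyphenyl)-3-(hydroxymethyl)-7-methoxy-2,3-dihydrobenzofuran-5-yl]methyl}dihydrofuran-2(3H)-one
Conditions: Bu4NF, AcOH (1:1, excess), THF, 0 °C → rt
Reagents that add atoms: none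
Why: Fluoride-mediated global desilylation of three aryl TIPS and three alkyl TBS ethers, buffered with acetic acid so that the phenols, the p-hydroxybenzylic alcohol, ring B and the lactone are not exposed to base (no quinone methide formation, no epimerisation).

**Compound list**

1 | vanillin (4-hydroxy-3-methoxybenzaldehyde) | COc1cc(C=O)ccc1O | starting material
2 | 3-methoxy-4-(TIPSO)benzaldehyde | COc1cc(C=O)ccc1O[Si](C(C)C)(C(C)C)C(C)C | intermediate
3 | [3-methoxy-4-(TIPSO)phenyl]methanol | COc1cc(CO)ccc1O[Si](C(C)C)(C(C)C)C(C)C | intermediate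
4 | 5-iodovanillin (4-hydroxy-3-iodo-5-methoxybenzaldehyde) | COc1cc(C=O)cc(I)c1O | starting material
5 | 3-iodo-5-methoxy-4-{[3-methoxy-4-(TIPSO)benzyl]oxy}benzaldehyde | COc1cc(C=O)cc(I)c1OCc1ccc(O[Si](C(C)C)(C(C)C)C(C)C)c(OC)c1 | intermediate
6 | (3-iodo-5-methoxy-4-{[3-methoxy-4-(TIPSO)benzyl]oxy}phenyl)methanol | COc1cc(CO)cc(I)c1OCc1ccc(O[Si](C(C)C)(C(C)C)C(C)C)c(OC)c1 | intermediate
7 | triethyl[(3-iodo-5-methoxy-4-{[3-methoxy-4-(TIPSO)benzyl]oxy}benzyl)oxy]silane | COc1cc(CO[Si](CC)(CC)CC)cc(I)c1OCc1ccc(O[Si](C(C)C)(C(C)C)C(C)C)c(OC)c1 | intermediate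
8 | ethyl diazoacetate | CCOC(=O)C=[N+]=[N-] | starting material
9 | ethyl 2-diazo-2-(3-methoxy-2-{[3-methoxy-4-(TIPSO)benzyl]oxy}-5-[(TESO)methyl]phenyl)acetate | CCOC(=O)C(=[N+]=[N-])c1cc(CO[Si](CC)(CC)CC)cc(OC)c1OCc1ccc(O[Si](C(C)C)(C(C)C)C(C)C)c(OC)c1 | intermediate
10 | ethyl (2R,3S)-7-methoxy-2-[3-methoxy-4-(TIPSO)phenyl]-5-[(TESO)methyl]-2,3-dihydrobenzofuran-3-carboxylate (cis) | CC[Si](CC)(CC)OCc1cc(OC)c2c(c1)[C@H](C(=O)OCC)[C@H](c1ccc(O[Si](C(C)C)(C(C)C)C(C)C)c(OC)c1)O2 | intermediate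
11 | ethyl (2R,3R)-7-methoxy-2-[3-methoxy-4-(TIPSO)phenyl]-5-[(TESO)methyl]-2,3-dihydrobenzofuran-3-carboxylate (trans) | CC[Si](CC)(CC)OCc1cc(OC)c2c(c1)[C@@H](C(=O)OCC)[C@H](c1ccc(O[Si](C(C)C)(C(C)C)C(C)C)c(OC)c1)O2 | intermediate
12 | {(2R,3S)-7-methoxy-2-[3-methoxy-4-(TIPSO)phenyl]-5-[(TESO)methyl]-2,3-dihydrobenzofuran-3-yl}methanol | CC[Si](CC)(CC)OCc1cc(OC)c2c(c1)[C@@H](CO)[C@H](c1ccc(O[Si](C(C)C)(C(C)C)C(C)C)c(OC)c1)O2 | intermediate
13 | (2R,3S)-3-[(TBSO)methyl]-7-methoxy-2-[3-methoxy-4-(TIPSO)phenyl]-5-[(TESO)methyl]-2,3-dihydrobenzofuran | CC[Si](CC)(CC)OCc1cc(OC)c2c(c1)[C@@H](CO[Si](C)(C)C(C)(C)C)[C@H](c1ccc(O[Si](C(C)C)(C(C)C)C(C)C)c(OC)c1)O2 | intermediate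
14 | {(2R,3S)-3-[(TBSO)methyl]-7-methoxy-2-[3-methoxy-4-(TIPSO)phenyl]-2,3-dihydrobenzofuran-5-yl}methanol | OCc1cc(OC)c2c(c1)[C@@H](CO[Si](C)(C)C(C)(C)C)[C@H](c1ccc(O[Si](C(C)C)(C(C)C)C(C)C)c(OC)c1)O2 | intermediate
15 | (2R,3S)-5-(bromomethyl)-3-[(TBSO)methyl]-7-methoxy-2-[3-methoxy-4-(TIPSO)phenyl]-2,3-dihydrobenzofuran | BrCc1cc(OC)c2c(c1)[C@@H](CO[Si](C)(C)C(C)(C)C)[C@H](c1ccc(O[Si](C(C)C)(C(C)C)C(C)C)c(OC)c1)O2 | intermediate
16 | methyl 3-bromo-4-hydroxy-5-methoxybenzoate | COC(=O)c1cc(Br)c(O)c(OC)c1 | starting material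
17 | methyl 3-bromo-5-methoxy-4-(TIPSO)benzoate | COC(=O)c1cc(Br)c(O[Si](C(C)C)(C(C)C)C(C)C)c(OC)c1 | intermediate
18 | (4S)-4-benzyl-1,3-oxazolidin-2-one | O=C1OC[C@H](Cc2ccccc2)N1 | starting material
19 | bromoacetyl bromide | BrCC(Br)=O | starting material
20 | (4S)-4-benzyl-3-(bromoacetyl)-1,3-oxazolidin-2-one | O=C1OC[C@H](Cc2ccccc2)N1C(=O)CBr | intermediate
21 | bromozinc enolate (Reformatsky reagent) of 20 | O=C1OC[C@H](Cc2ccccc2)N1C(=O)C[Zn]Br | intermediate
22 | (4S)-4-benzyl-3-{2-[3-methoxy-5-(methoxycarbonyl)-2-(TIPSO)phenyl]acetyl}-1,3-oxazolidin-2-one | O=C1OC[C@H](Cc2ccccc2)N1C(=O)Cc1cc(C(=O)OC)cc(OC)c1O[Si](C(C)C)(C(C)C)C(C)C | intermediate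
23 | trimethylsilyl ether of 24 | COc1cc([C@@H](O[Si](C)(C)C)[C@H](C(=O)N2C(=O)OC[C@@H]2Cc2ccccc2)c2cc(C(=O)OC)cc(OC)c2O[Si](C(C)C)(C(C)C)C(C)C)ccc1O[Si](C(C)C)(C(C)C)C(C)C | intermediate
24 | (4S)-4-benzyl-3-{(2R,3S)-3-hydroxy-2-[3-methoxy-5-(methoxycarbonyl)-2-(TIPSO)phenyl]-3-[3-methoxy-4-(TIPSO)phenyl]propanoyl}-1,3-oxazolidin-2-one | COc1cc([C@@H](O)[C@H](C(=O)N2C(=O)OC[C@@H]2Cc2ccccc2)c2cc(C(=O)OC)cc(OC)c2O[Si](C(C)C)(C(C)C)C(C)C)ccc1O[Si](C(C)C)(C(C)C)C(C)C | intermediate
25 | methyl 3-{(1S,2S)-1,3-dihydroxy-1-[3-methoxy-4-(TIPSO)phenyl]propan-2-yl}-5-methoxy-4-(TIPSO)benzoate | COc1cc([C@@H](O)[C@H](CO)c2cc(C(=O)OC)cc(OC)c2O[Si](C(C)C)(C(C)C)C(C)C)ccc1O[Si](C(C)C)(C(C)C)C(C)C | intermediate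
26 | methyl 3-{(1S,2S)-1,3-bis(TBSO)-1-[3-methoxy-4-(TIPSO)phenyl]propan-2-yl}-5-methoxy-4-(TIPSO)benzoate | COc1cc([C@@H](O[Si](C)(C)C(C)(C)C)[C@H](CO[Si](C)(C)C(C)(C)C)c2cc(C(=O)OC)cc(OC)c2O[Si](C(C)C)(C(C)C)C(C)C)ccc1O[Si](C(C)C)(C(C)C)C(C)C | intermediate
27 | ArE-methanol | COc1cc([C@@H](O[Si](C)(C)C(C)(C)C)[C@H](CO[Si](C)(C)C(C)(C)C)c2cc(CO)cc(OC)c2O[Si](C(C)C)(C(C)C)C(C)C)ccc1O[Si](C(C)C)(C(C)C)C(C)C | intermediate
28 | ArE-methyl bromide | COc1cc([C@@H](O[Si](C)(C)C(C)(C)C)[C@H](CO[Si](C)(C)C(C)(C)C)c2cc(CBr)cc(OC)c2O[Si](C(C)C)(C(C)C)C(C)C)ccc1O[Si](C(C)C)(C(C)C)C(C)C | intermediate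
29 | methyl 4-chloro-4-oxobutanoate | COC(=O)CCC(Cl)=O | starting material
30 | (4S)-4-benzyl-3-(4-methoxy-4-oxobutanoyl)-1,3-oxazolidin-2-one | O=C1OC[C@H](Cc2ccccc2)N1C(=O)CCC(=O)OC | intermediate
31 | methyl (3S)-3-(ArE-methyl)-4-[(4S)-4-benzyl-2-oxo-1,3-oxazolidin-3-yl]-4-oxobutanoate | COc1cc([C@@H](O[Si](C)(C)C(C)(C)C)[C@H](CO[Si](C)(C)C(C)(C)C)c2cc(C[C@H](C(=O)N3C(=O)OC[C@@H]3Cc3ccccc3)CC(=O)OC)cc(OC)c2O[Si](C(C)C)(C(C)C)C(C)C)ccc1O[Si](C(C)C)(C(C)C)C(C)C | intermediate
32 | methyl (3S)-3-(ArE-methyl)-4-hydroxybutanoate | COc1cc([C@@H](O[Si](C)(C)C(C)(C)C)[C@H](CO[Si](C)(C)C(C)(C)C)c2cc(C[C@H](CO)CC(=O)OC)cc(OC)c2O[Si](C(C)C)(C(C)C)C(C)C)ccc1O[Si](C(C)C)(C(C)C)C(C)C | intermediate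
33 | (4S)-4-(ArE-methyl)dihydrofuran-2(3H)-one | COc1cc([C@@H](O[Si](C)(C)C(C)(C)C)[C@H](CO[Si](C)(C)C(C)(C)C)c2cc(C[C@@H]3COC(=O)C3)cc(OC)c2O[Si](C(C)C)(C(C)C)C(C)C)ccc1O[Si](C(C)C)(C(C)C)C(C)C | intermediate
34 | (3S,4S)-4-(ArE-methyl)-3-({(2R,3S)-3-[(TBSO)methyl]-7-methoxy-2-[3-methoxy-4-(TIPSO)phenyl]-2,3-dihydrobenzofuran-5-yl}methyl)dihydrofuran-2(3H)-one | COc1cc([C@@H](O[Si](C)(C)C(C)(C)C)[C@H](CO[Si](C)(C)C(C)(C)C)c2cc(C[C@@H]3COC(=O)[C@H]3Cc3cc(OC)c4c(c3)[C@@H](CO[Si](C)(C)C(C)(C)C)[C@H](c3ccc(O[Si](C(C)C)(C(C)C)C(C)C)c(OC)c3)O4)cc(OC)c2O[Si](C(C)C)(C(C)C)C(C)C)ccc1O[Si](C(C)C)(C(C)C)C(C)C | intermediate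
35 | CNP0199264.1, (3S,4S)-4-{3-[(1S,2S)-1,3-dihydroxy-1-(4-hydroxy-3-methoxyphenyl)propan-2-yl]-4-hydroxy-5-methoxybenzyl}-3-{[(2R,3S)-2-(4-hydroxy-3-methoxyphenyl)-3-(hydroxymethyl)-7-methoxy-2,3-dihydrobenzofuran-5-yl]methyl}dihydrofuran-2(3H)-one | COc1cc([C@@H](O)[C@H](CO)c2cc(C[C@@H]3COC(=O)[C@H]3Cc3cc(OC)c4c(c3)[C@@H](CO)[C@H](c3ccc(O)c(OC)c3)O4)cc(OC)c2O)ccc1O | target

**Step count and risks**

Total step count: 24. Longest linear sequence: 13 steps (steps 1 to 11, then 23 and 24).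

Steps most likely to fail:

Step 7. The catalyst may discriminate poorly between the two enantiotopic benzylic hydrogens of this methoxy-flanked ether, or the carbene may be diverted to addition onto ring C, giving low enantiomeric purity or yield. The fallback keeps the same ring closure but moves the stereochemical control to a covalently bound chiral ester. It sets out from 7: the palladium coupling of step 6 is run with (1R,2S,5R)-menthyl diazoacetate to give the menthyl diazo ester F1. Insertion with achiral Rh2(OAc)4 followed by DBU gives the trans esters as two diastereomers, from which the (2R,3R) menthyl ester F2 is separated by crystallisation or chromatography. Reduction of F2 with iBu2AlH gives 12, where the route is rejoined.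

Step 14. Transmetalation and reductive elimination next to the bulky ortho TIPSO group may be slow, so that protonation or self-condensation of the zinc enolate wins. The fallback builds the arylacetic acid first and attaches the auxiliary afterwards. It sets out from 17: Stille–Migita allylation (allyltributylstannane, Pd(PPh3)4, toluene, 100 °C) gives the allyl arene F3. Lemieux–Johnson cleavage (OsO4 cat., NaIO4, 2,6-lutidine, dioxane–water) gives the arylacetaldehyde F4, and Pinnick oxidation (NaClO2, NaH2PO4, 2-methyl-2-butene) gives the arylacetic acid F5. Acylation of 18 through the mixed pivalic anhydride (pivaloyl chloride, Et3N, LiCl, THF) gives 22, where the route is rejoined.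

Step 15. The anti selectivity may erode through a competing open transition state of the hindered ortho-substituted arylacetyl enolate, or through retro-aldol equilibration of the electron-rich benzylic carbinol. The fallback sets the carbinol centre by reagent-controlled ketone reduction instead of aldol diastereoselection. It sets out from 25, carried through step 16 as a mixture with its C-1 epimer: selective primary silylation (TBSCl, imidazole, CH2Cl2, 0 °C) gives the mono-silyl ether F6 as both carbinol epimers. Dess–Martin oxidation converges them to the aryl ketone F7. Corey–Bakshi–Shibata reduction with the methyl oxazaborolidine (whichever enantiomer delivers the required epimer) and BH3·SMe2 at −20 °C gives the (1S) alcohol F8, and silylation with TBSOTf and 2,6-lutidine gives 26, where the route is rejoined.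

**Further compounds**

F1 | step 7 | (1R,2S,5R)-menthyl 2-diazo-2-(3-methoxy-2-{[3-methoxy-4-(TIPSO)benzyl]oxy}-5-[(TESO)methyl]phenyl)acetate | CC(C)[C@@H]1CC[C@@H](C)C[C@H]1OC(=O)C(=[N+]=[N-])c1cc(CO[Si](CC)(CC)CC)cc(OC)c1OCc1ccc(O[Si](C(C)C)(C(C)C)C(C)C)c(OC)c1
F2 | step 7 | (1R,2S,5R)-menthyl (2R,3R)-7-methoxy-2-[3-methoxy-4-(TIPSO)phenyl]-5-[(TESO)methyl]-2,3-dihydrobenzofuran-3-carboxylate | CC[Si](CC)(CC)OCc1cc(OC)c2c(c1)[C@@H](C(=O)O[C@@H]1C[C@H](C)CC[C@H]1C(C)C)[C@H](c1ccc(O[Si](C(C)C)(C(C)C)C(C)C)c(OC)c1)O2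
F3 | step 14 | methyl 3-allyl-5-methoxy-4-(TIPSO)benzoate | COC(=O)c1cc(CC=C)c(O[Si](C(C)C)(C(C)C)C(C)C)c(OC)c1
F4 | step 14 | methyl 3-methoxy-5-(2-oxoethyl)-4-(TIPSO)benzoate | COC(=O)c1cc(CC=O)c(O[Si](C(C)C)(C(C)C)C(C)C)c(OC)c1
F5 | step 14 | 2-[3-methoxy-5-(methoxycarbonyl)-2-(TIPSO)phenyl]acetic acid | COC(=O)c1cc(CC(=O)O)c(O[Si](C(C)C)(C(C)C)C(C)C)c(OC)c1
F6 | step 15 | methyl 3-{(2S)-3-(TBSO)-1-hydroxy-1-[3-methoxy-4-(TIPSO)phenyl]propan-2-yl}-5-methoxy-4-(TIPSO)benzoate (both C-1 epimers) | COc1cc(C(O)[C@H](CO[Si](C)(C)C(C)(C)C)c2cc(C(=O)OC)cc(OC)c2O[Si](C(C)C)(C(C)C)C(C)C)ccc1O[Si](C(C)C)(C(C)C)C(C)C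
F7 | step 15 | methyl 3-{(2S)-1-(TBSO)-3-[3-methoxy-4-(TIPSO)phenyl]-3-oxopropan-2-yl}-5-methoxy-4-(TIPSO)benzoate | COc1cc(C(=O)[C@H](CO[Si](C)(C)C(C)(C)C)c2cc(C(=O)OC)cc(OC)c2O[Si](C(C)C)(C(C)C)C(C)C)ccc1O[Si](C(C)C)(C(C)C)C(C)C
F8 | step 15 | methyl 3-{(1S,2S)-3-(TBSO)-1-hydroxy-1-[3-methoxy-4-(TIPSO)phenyl]propan-2-yl}-5-methoxy-4-(TIPSO)benzoate | COc1cc([C@@H](O)[C@H](CO[Si](C)(C)C(C)(C)C)c2cc(C(=O)OC)cc(OC)c2O[Si](C(C)C)(C(C)C)C(C)C)ccc1O[Si](C(C)C)(C(C)C)C(C)C
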